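## The problem

Selaginellin is built on one benzene ring (ring A) that carries four different carbon substituents on four adjacent carbons: going round the ring, C5 bears CH2OH, C6 the (4-hydroxyphenyl)ethynyl group, C1 the methide carbon and C2 a 4-hydroxyphenyl ring, while C3 and C4 are CH. The methide carbon also bears a 4-hydroxyphenyl ring and is the exocyclic terminus of the cyclohexadienone ring. The molecule has no stereocentre, so the task is purely regiochemical: the substituents must come in a fixed order, and C1 and C6, each flanked on both sides, are the positions where bonds are hardest to make on a finished arene. The para-quinone methide is an electrophile that tolerates neither nucleophiles nor reductants, so it is best unveiled last from a triarylcarbinol, which ionises under acid and loses a phenolic proton. The diarylalkyne next to that carbinol can be attacked by the carbinol oxygen under metal or base catalysis, so it should be completed late and under mild conditions. The benzylic alcohol and the four phenolic oxygens need protecting groups that all fall in one mild acid step. What makes the key step possible is the ortho relationship between the methide carbon (on C1) and the first alkyne carbon (on C6): with one oxygen between them they are C5 and C2 of a 5,5-diarylfuran-2(5H)-one whose C3=C4 double bond is the C6–C1 bond of ring A. The other four ring atoms (C2 with C3, C5 with C4) are then two 1-substituted vinyl groups on that double bond, and the missing C3–C4 bond can be closed by a 6π-electrocyclisation.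

## Retrosynthesis

**25 to 23.** No C–C bond is cut. The quinone methide 25 is the dehydrated form of the pentahydroxy carbinol 24, which is the deprotected form of carbinol 23. The alternatives (oxidising a triarylmethane, or adding an aryl nucleophile to a quinone) would operate on unprotected, electrophilic material. In 23 the phenols are methoxymethyl (MOM) ethers and the primary alcohol is a tert-butyldimethylsilyl (TBS) ether. Both groups leave under the mild acid that also ionises the carbinol, so one operation must do everything.

**23 to 20 and 22.** The C(sp)–C(aryl) bond of the alkyne is cut (Sonogashira coupling). The neighbouring cut would bring the aryl group and the second alkyne carbon in together as a benzylic carbanion adding to a lactone. That leads to a keto intermediate whose enol derivative must be eliminated next to a free tertiary alkoxide, and the alkoxide is placed to add back to it. The terminal alkyne 20 avoids this. The aryl iodide 22 is one step from 4-iodophenol 21. The coupling must run cold enough that the carbinol oxygen does not add to the alkyne.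

**20 to 18 to 17.** The C≡C bond is cut back to an aldehyde carbon by a one-carbon homologation. The aldehyde (open form 19) and the carbinol oxygen are tied together as lactol 18, the half-reduced form of the 3,3-diarylphthalide 17. The lactone of 17 therefore holds both the future carbinol oxygen and the first alkyne carbon. Phthalide 17 is a stable, non-electrophilic compound with ring A complete. The forward reaction needs the lactol to open under basic conditions despite the gem-diaryl group.

**17 to 16 to 15.** Dehydrogenation relates 17 to the 5,6-dihydrophthalide 16, and the C3–C4 bond of ring A is then cut. This is the key disconnection. A Diels–Alder reaction or a cyclotrimerisation would cut more bonds, but each would raise a regiochemical question. The electrocyclisation raises none, because the triene 15 already fixes the order of all four substituents. Triene 15 contains no carbocyclic ring A at all, only a butenolide with two vinyl groups. The forward reaction needs thermal closure to be faster than polymerisation of the two 1,1-disubstituted alkenes.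

**15 to 14 and 13; 14 to 5 and 10.** The two C(sp2)–C(sp2) bonds from the butenolide to the vinyl groups are cut (Suzuki–Miyaura couplings). The C4 chlorine of 5 is a vinylogous acyl chloride and reacts first, so the aryl-bearing vinylboronate 10 is introduced there. The silyloxymethyl vinylboronate 13 then replaces the C3 chlorine of 14. This order puts the aryl group on ring A C2 and the CH2O group on C5. The first coupling must be site-selective and the second must tolerate a hindered α-chloro lactone.

**5 to 4 to 1 and 2.** The two aryl–carbon bonds at the quaternary carbon are cut (double Friedel–Crafts condensation of dichloromaleic anhydride 1 with two molecules of phenol 2, through the mono-aryl hydroxy lactone 3). The most crowded carbon of the target is thus made first, on a four-carbon anhydride. MOM protection of bisphenol 4 gives 5.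

**Side chains.** Boronate 10 comes from 4-hydroxyacetophenone 6 through MOM ether 7, enolate 8 and vinyl triflate 9. Boronate 13 comes from propargyl alcohol 11 through silyl ether 12 by a copper-catalysed protoboration that places boron on the internal carbon.

## Roads not taken

Alternative 1: chloroaryne three-component coupling. The cut treats ring A as a purchased benzene and disconnects the C2–aryl and C1–carbonyl bonds together. In the forward key step an ortho-magnesiated aryl sulfonate expels sulfonate to give a 3-chloroaryne. An aryl Grignard reagent adds at C2, away from the chlorine, whose inductive effect stabilises the carbanion developing at C1. The new C1–magnesium bond is then acylated by an N-methoxy-N-methylbenzamide to give {3-chloro-4'-(methoxymethoxy)-4-[(triisopropylsilyloxy)methyl]biphenyl-2-yl}[4-(methoxymethoxy)phenyl]methanone A1. The merits are convergence and modularity: no ring is built, and A1 leads to the target by the classical sequence of ketone, carbinol and methide. The weak points are several. The aryne precursor is a 1,2,3,4-tetrasubstituted benzene that must itself be made in several directed steps. Acylating a 2,6-disubstituted arylmagnesium with a Weinreb-type amide is slow and competes with protonation. Ketone A1 then needs a Sonogashira coupling at a di-ortho-substituted aryl chloride next to a benzophenone, and an aryllithium addition to that very hindered carbonyl group. In comparison, the way from A1 to the target is probably shorter than the chosen plan's way from 17. Against that, the chosen plan fixes the order of substituents by connectivity, not by an inductive bias. It also makes the most crowded bonds (those at the carbinol carbon) first on a small molecule, and never has to substitute a hindered aryl chloride.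

Alternative 2: silicon-tethered [2+2+2] cyclotrimerisation. The cut removes C1–C6, C2–C3 and C4–C5 at once. In the forward key step, under RhCl(PPh3)3 catalysis, the silyl-ether-tethered diyne dimethyl[3-(methoxymethoxy)prop-1-yn-1-yl]{[1,1,3-tris(4-(methoxymethoxy)phenyl)prop-2-yn-1-yl]oxy}silane A2 takes up one molecule of acetylene A3. The product is the benzoxasilole 7-[(methoxymethoxy)methyl]-1,1-dimethyl-3,3,4-tris[4-(methoxymethoxy)phenyl]-1,3-dihydro-2,1-benzoxasilole A4. The merits are that ring A and all four substituents appear in one step, that the tether of A2 removes any regiochemical doubt, and that the carbinol oxygen is already in place in A4. The weak points begin with the intermolecular third alkyne: A3 is a gas that must be used in excess, and its own trimerisation and the dimerisation of A2 compete with the wanted reaction. Both tethered alkynes of A2 are hindered and flank a quaternary carbon. The aryl–silicon bond of A4 sits at the most crowded ring position and must be turned into the aryl–alkynyl bond; ipso-halogenation there competes with halogenation of the electron-rich MOM-aryl rings. The alkyl MOM ether of A4 also needs stronger acid at the end than the chosen TBS ether. In comparison, this road has fewer steps on paper and forms more bonds in its key step. The chosen plan sets against it that every C–C bond is made by a precedented cross-coupling or pericyclic step, and that C6 arrives as a lactone carbonyl, whose conversion to an alkyne is routine, not as a C–Si bond.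

Alternative 3: formal [3+3] cyclocondensation to a 6-arylsalicylate. The cut removes C4–C5 and C1–C2. In the forward key step TiCl4 activates a 3-silyloxy-1-arylpropenone, and the terminal carbon of a 1,3-bis(silyloxy)-1,3-diene attacks its silyloxy-bearing CH. The central diene carbon then closes onto the aryl ketone in a Mukaiyama aldol reaction, and loss of silanol and water gives methyl 3-[(tert-butyldiphenylsilyloxy)methyl]-2-hydroxy-6-[4-(triisopropylsilyloxy)phenyl]benzoate A5. The merits are cheap acyclic precursors and an arene that forms directly at the right oxidation level with well-understood regiochemistry. The phenol of A5 at C6 is a handle for the alkyne (triflate, then Sonogashira coupling), and the ester of A5 is the future methide carbon. The weak points lie after the key step. Two aryl nucleophiles must add to the ester of A5, which is flanked by two ortho substituents; such double additions are slow and tend to stop at the ketone. TiCl4 rules out acetal protecting groups, so a silyl ether set must be carried through aryllithium chemistry, and the terminal silyloxymethyl group of the diene can be lost by elimination. In comparison, this road builds ring A, as A5, in fewer steps than the chosen plan, which needs two couplings, a closure and a dehydrogenation. The chosen plan has the diaryl-substituted carbon in place from step 1, made by a condensation on an unhindered anhydride, so the hardest bond set of the [3+3] road is never required.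

Key step: step 10

Remark on the chemistry: the target is achiral and is taken as the quinone methide tautomer; the stereocentres in 3, 18 and in some fallback compounds are racemic and are erased in later steps.

## Route

Step 1
Reactants: 1 dichloromaleic anhydride; 2 phenol
Product: 4 3,4-dichloro-5,5-bis(4-hydroxyphenyl)furan-2(5H)-one, via mono-aryl hydroxy lactone 3 (not isolated)
Conditions: 2 (2.5 equiv in all), MeSO3H, 90 °C
Reagents that add atoms: phenol (a second molecule of 2), Oc1ccccc1
Why: Friedel–Crafts acylation of one phenol by the protonated anhydride gives the aroyl acid, which rests as hydroxy lactone 3; acid ionises C5 of 3 to a cation stabilised by the 4-hydroxyphenyl group, and this arylates the second phenol at its para position with loss of water (phenolphthalein-type condensation of a cyclic anhydride). The two chlorine atoms leave the double bond fully substituted, which disfavours Michael-type arylation.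

Step 2
Reactants: 4 3,4-dichloro-5,5-bis(4-hydroxyphenyl)furan-2(5H)-one
Product: 5 3,4-dichloro-5,5-bis[4-(methoxymethoxy)phenyl]furan-2(5H)-one
Conditions: MOMCl, i-Pr2NEt, CH2Cl2, 0 °C → rt
Reagents that add atoms: chloromethyl methyl ether, COCCl
Why: O-alkylation of the two phenols as MOM ethers; the hindered amine base is not nucleophilic enough to displace the vinylogous acyl chloride at C4, and adding it last to a solution that already holds excess MOMCl keeps free phenoxide from doing so.

Step 3
Reactants: 6 4-hydroxyacetophenone
Product: 7 1-[4-(methoxymethoxy)phenyl]ethan-1-one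
Conditions: MOMCl, i-Pr2NEt, CH2Cl2, 0 °C → rt
Reagents that add atoms: chloromethyl methyl ether, COCCl
Why: Standard MOM protection of a phenol, giving the same protecting group as in 5 so that all phenolic groups leave together at the end.

Step 4
Reactants: 7 1-[4-(methoxymethoxy)phenyl]ethan-1-one
Product: 9 1-[4-(methoxymethoxy)phenyl]ethenyl trifluoromethanesulfonate, via potassium enolate 8 (not isolated)
Conditions: KN(SiMe3)2, THF, −78 °C; then PhNTf2, −78 → 0 °C
Reagents that add atoms: N-phenylbis(trifluoromethanesulfonimide), O=S(=O)(N(c1ccccc1)S(=O)(=O)C(F)(F)F)C(F)(F)F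
Why: Enol triflate formation: the methyl ketone has a single enolisable site, and O-sulfonylation of enolate 8 gives the 1-arylvinyl triflate; the electron-rich triflate is acid-labile and should be purified on base-washed silica and used promptly.

Step 5
Reactants: 9 1-[4-(methoxymethoxy)phenyl]ethenyl trifluoromethanesulfonate
Product: 10 2-{1-[4-(methoxymethoxy)phenyl]ethenyl}-4,4,5,5-tetramethyl-1,3,2-dioxaborolane
Conditions: B2pin2, PdCl2(PPh3)2 (3 mol %), PPh3 (6 mol %), KOPh, toluene, 50 °C
Reagents that add atoms: bis(pinacolato)diboron, CC1(C)OB(OC1(C)C)B1OC(C)(C)C(C)(C)O1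
Why: Miyaura borylation of an alkenyl triflate; the weak phenoxide base activates the diboron without promoting Suzuki coupling of the product with unreacted triflate.

Step 6
Reactants: 11 propargyl alcohol
Product: 12 tert-butyldimethyl(prop-2-yn-1-yloxy)silane
Conditions: TBSCl, imidazole, CH2Cl2, 0 °C → rt
Reagents that add atoms: tert-butyldimethylsilyl chloride, CC(C)(C)[Si](C)(C)Cl
Why: Standard silylation of a primary alcohol; TBS is chosen because a primary TBS ether is cleaved by the same mild acid as phenolic MOM ethers, whereas an alkyl MOM ether would need harsher acid in the last step.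

Step 7
Reactants: 12 tert-butyldimethyl(prop-2-yn-1-yloxy)silane
Product: 13 tert-butyldimethyl{[2-(4,4,5,5-tetramethyl-1,3,2-dioxaborolan-2-yl)prop-2-en-1-yl]oxy}silane
Conditions: B2pin2, MeOH (2 equiv), (SIMes)CuCl (2 mol %; SIMes = 1,3-bis(2,4,6-trimethylphenyl)imidazolidin-2-ylidene), NaOt-Bu (5 mol %), THF, −50 → −15 °C
Reagents that add atoms: bis(pinacolato)diboron, CC1(C)OB(OC1(C)C)B1OC(C)(C)C(C)(C)O1
Why: Copper-catalysed protoboration of a terminal alkyne: the carbene–copper–boryl species adds syn across the triple bond and, with an N-aryl carbene ligand and a propargylic oxygen, places boron on the internal carbon; methanol then protonates the vinyl–copper bond.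

Step 8
Reactants: 5 3,4-dichloro-5,5-bis[4-(methoxymethoxy)phenyl]furan-2(5H)-one; 10 2-{1-[4-(methoxymethoxy)phenyl]ethenyl}-4,4,5,5-tetramethyl-1,3,2-dioxaborolane
Product: 14 3-chloro-5,5-bis[4-(methoxymethoxy)phenyl]-4-{1-[4-(methoxymethoxy)phenyl]ethenyl}furan-2(5H)-one
Conditions: Pd(PPh3)4 (5 mol %), CsF, dioxane, 70 °C; 10 (1.05 equiv)
Reagents that add atoms: none
Why: Suzuki–Miyaura coupling; zerovalent palladium inserts first into the C4–Cl bond, the β-position of the unsaturated lactone and a vinylogous acyl chloride, as in known C4-selective couplings of 3,4-dihalofuran-2(5H)-ones. A triphenylphosphine catalyst of moderate activity and one equivalent of boronate should leave the C3 chloride untouched.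

Step 9
Reactants: 14 3-chloro-5,5-bis[4-(methoxymethoxy)phenyl]-4-{1-[4-(methoxymethoxy)phenyl]ethenyl}furan-2(5H)-one; 13 tert-butyldimethyl{[2-(4,4,5,5-tetramethyl-1,3,2-dioxaborolan-2-yl)prop-2-en-1-yl]oxy}silane
Product: 15 3-[3-(tert-butyldimethylsilyloxy)prop-1-en-2-yl]-5,5-bis[4-(methoxymethoxy)phenyl]-4-{1-[4-(methoxymethoxy)phenyl]ethenyl}furan-2(5H)-one
Conditions: Pd(OAc)2 (5 mol %), SPhos (10 mol %), K3PO4, toluene–H2O (10:1), 70 °C, degassed
Reagents that add atoms: none
Why: Suzuki–Miyaura coupling of the remaining α-chloro lactone; the bulky, electron-rich biarylphosphine promotes insertion into the hindered C3–Cl bond and transmetalation of the 1,1-disubstituted vinylboronate. Any triene that closes at this temperature is already the product of step 10 and can be carried forward with the rest.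

Step 10
Reactants: 15 3-[3-(tert-butyldimethylsilyloxy)prop-1-en-2-yl]-5,5-bis[4-(methoxymethoxy)phenyl]-4-{1-[4-(methoxymethoxy)phenyl]ethenyl}furan-2(5H)-one
Product: 16 7-[(tert-butyldimethylsilyloxy)methyl]-3,3,4-tris[4-(methoxymethoxy)phenyl]-5,6-dihydroisobenzofuran-1(3H)-one
Conditions: BHT (10 mol %), degassed o-xylene (0.01 M), 140 °C, Ar
Reagents that add atoms: none
Why: Both vinyl groups sit on the same side of the ring double bond of the furanone, so the triene can adopt its s-cis,s-cis conformer on heating, and an orbital-symmetry-allowed thermal disrotatory 6π-electrocyclisation then joins the two CH2 termini. The closest known reaction type is the thermal 6π-electrocyclisation of 1,3,5-hexatrienes whose central double bond lies in a ring (3,4-dialkenyl maleic anhydrides, maleimides and furanones, 2,3-divinyl heteroarenes), followed by dehydrogenation to the arene. Ring A closes as a six-membered carbocycle by formation of the single σ bond between ring A C3 and C4 through a boat-like transition state, giving a cyclohexa-1,3-diene whose double bonds (C1=C2 and C5=C6) are exocyclic to the lactone. No stereocentre is formed, because both termini are unsubstituted and become ring CH2 groups. There is no regiochemical choice; the selectivity needed is closure over radical polymerisation or dimerisation of the two 1,1-disubstituted alkenes, and this is secured by the enforced cis geometry, high dilution, exclusion of oxygen and the radical inhibitor. No sigmatropic hydrogen shift can compete, because neither terminus carries an sp3 C–H bond. The main strain in the transition state is the contact between the vinyl aryl group and the gem-diaryl carbon, which is also present in the product; if closure is slow the temperature can be raised to about 180 °C in 1,2-dichlorobenzene.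

Step 11
Reactants: 16 7-[(tert-butyldimethylsilyloxy)methyl]-3,3,4-tris[4-(methoxymethoxy)phenyl]-5,6-dihydroisobenzofuran-1(3H)-one
Product: 17 7-[(tert-butyldimethylsilyloxy)methyl]-3,3,4-tris[4-(methoxymethoxy)phenyl]isobenzofuran-1(3H)-one
Conditions: DDQ (1.2 equiv), toluene, rt → 60 °C
Reagents that add atoms: none
Why: Quinone dehydrogenation of a cyclohexa-1,3-diene: hydride abstraction from a ring CH2 gives a cyclohexadienyl cation, and proton loss aromatises it. MOM and silyl ethers are inert to DDQ under these conditions.

Step 12
Reactants: 17 7-[(tert-butyldimethylsilyloxy)methyl]-3,3,4-tris[4-(methoxymethoxy)phenyl]isobenzofuran-1(3H)-one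
Product: 18 7-[(tert-butyldimethylsilyloxy)methyl]-3,3,4-tris[4-(methoxymethoxy)phenyl]-1,3-dihydroisobenzofuran-1-ol (racemic)
Conditions: i-Bu2AlH (1.2 equiv), CH2Cl2, −78 °C; aq. KNaC4H4O6 work-up
Reagents that add atoms: none
Why: Half-reduction of a lactone to a lactol; the aluminium hemiacetal is stable at −78 °C and does not reduce further. The new hemiacetal centre forms as a racemate and is destroyed in step 13.

Step 13
Reactants: 18 7-[(tert-butyldimethylsilyloxy)methyl]-3,3,4-tris[4-(methoxymethoxy)phenyl]-1,3-dihydroisobenzofuran-1-ol
Product: 20 {3-[(tert-butyldimethylsilyloxy)methyl]-2-ethynyl-6-[4-(methoxymethoxy)phenyl]phenyl}bis[4-(methoxymethoxy)phenyl]methanol, via ring-opened hydroxy aldehyde 19 (not isolated)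
Conditions: dimethyl (1-diazo-2-oxopropyl)phosphonate (3 equiv), K2CO3, MeOH–THF (2:1), 0 °C → rt
Reagents that add atoms: dimethyl (1-diazo-2-oxopropyl)phosphonate, COP(=O)(OC)C(=[N+]=[N-])C(C)=O
Why: Ohira–Bestmann (Seyferth–Gilbert) homologation, known on lactols: methanolysis of the reagent gives the diazomethylphosphonate anion, which traps the small equilibrium amount of aldehyde 19. Loss of phosphate and N2 and a 1,2-hydrogen shift then give the terminal alkyne; the tertiary alcohol is too hindered to interfere.

Step 14
Reactants: 21 4-iodophenol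
Product: 22 1-iodo-4-(methoxymethoxy)benzene
Conditions: MOMCl, i-Pr2NEt, CH2Cl2, 0 °C → rt
Reagents that add atoms: chloromethyl methyl ether, COCCl
Why: Standard MOM protection of a phenol.

Step 15
Reactants: 20 {3-[(tert-butyldimethylsilyloxy)methyl]-2-ethynyl-6-[4-(methoxymethoxy)phenyl]phenyl}bis[4-(methoxymethoxy)phenyl]methanol; 22 1-iodo-4-(methoxymethoxy)benzene
Product: 23 {3-[(tert-butyldimethylsilyloxy)methyl]-6-[4-(methoxymethoxy)phenyl]-2-{[4-(methoxymethoxy)phenyl]ethynyl}phenyl}bis[4-(methoxymethoxy)phenyl]methanol
Conditions: PdCl2(PPh3)2 (3 mol %), CuI (5 mol %), Et3N–THF (1:1), rt, degassed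
Reagents that add atoms: none
Why: Sonogashira coupling of a terminal alkyne with an aryl iodide, which proceeds at room temperature; the low temperature and amine base should keep the neighbouring tertiary alcohol from adding to the alkyne.

Step 16
Reactants: 23 {3-[(tert-butyldimethylsilyloxy)methyl]-6-[4-(methoxymethoxy)phenyl]-2-{[4-(methoxymethoxy)phenyl]ethynyl}phenyl}bis[4-(methoxymethoxy)phenyl]methanol
Product: 25 selaginellin, via pentahydroxy carbinol 24 (not isolated)
Conditions: HCl (1.25 M in MeOH)–THF, rt → 40 °C; then aq. NaHCO3
Reagents that add atoms: none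
Why: Acid-mediated global deprotection: the four aryl MOM acetals and the primary silyl ether are solvolysed to give 24. The triarylcarbinol then ionises to a cation stabilised by two 4-hydroxyphenyl rings, and loss of a phenolic proton gives the quinone methide, the stable form of a 4-hydroxy-substituted triarylcarbinol.

## Compound list

1 | dichloromaleic anhydride | O=C1OC(=O)C(Cl)=C1Cl | starting material
2 | phenol | Oc1ccccc1 | starting material
3 | 3,4-dichloro-5-hydroxy-5-(4-hydroxyphenyl)furan-2(5H)-one (racemic) | O=C1OC(O)(c2ccc(O)cc2)C(Cl)=C1Cl | intermediate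
4 | 3,4-dichloro-5,5-bis(4-hydroxyphenyl)furan-2(5H)-one | O=C1OC(c2ccc(O)cc2)(c2ccc(O)cc2)C(Cl)=C1Cl | intermediate
5 | 3,4-dichloro-5,5-bis[4-(methoxymethoxy)phenyl]furan-2(5H)-one | O=C1OC(c2ccc(OCOC)cc2)(c2ccc(OCOC)cc2)C(Cl)=C1Cl | intermediate
6 | 4-hydroxyacetophenone | CC(=O)c1ccc(O)cc1 | starting material
7 | 1-[4-(methoxymethoxy)phenyl]ethan-1-one | CC(=O)c1ccc(OCOC)cc1 | intermediate
8 | potassium 1-[4-(methoxymethoxy)phenyl]ethen-1-olate | [K+].[O-]C(=C)c1ccc(OCOC)cc1 | intermediate
9 | 1-[4-(methoxymethoxy)phenyl]ethenyl trifluoromethanesulfonate | C=C(OS(=O)(=O)C(F)(F)F)c1ccc(OCOC)cc1 | intermediate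
10 | 2-{1-[4-(methoxymethoxy)phenyl]ethenyl}-4,4,5,5-tetramethyl-1,3,2-dioxaborolane | C=C(B1OC(C)(C)C(C)(C)O1)c1ccc(OCOC)cc1 | intermediate
11 | propargyl alcohol | C#CCO | starting material
12 | tert-butyldimethyl(prop-2-yn-1-yloxy)silane | C#CCO[Si](C)(C)C(C)(C)C | intermediate
13 | tert-butyldimethyl{[2-(4,4,5,5-tetramethyl-1,3,2-dioxaborolan-2-yl)prop-2-en-1-yl]oxy}silane | C=C(CO[Si](C)(C)C(C)(C)C)B1OC(C)(C)C(C)(C)O1 | intermediate
14 | 3-chloro-5,5-bis[4-(methoxymethoxy)phenyl]-4-{1-[4-(methoxymethoxy)phenyl]ethenyl}furan-2(5H)-one | O=C1OC(c2ccc(OCOC)cc2)(c2ccc(OCOC)cc2)C(C(=C)c2ccc(OCOC)cc2)=C1Cl | intermediate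
15 | 3-[3-(tert-butyldimethylsilyloxy)prop-1-en-2-yl]-5,5-bis[4-(methoxymethoxy)phenyl]-4-{1-[4-(methoxymethoxy)phenyl]ethenyl}furan-2(5H)-one | C=C(CO[Si](C)(C)C(C)(C)C)C1=C(C(=C)c2ccc(OCOC)cc2)C(c2ccc(OCOC)cc2)(c2ccc(OCOC)cc2)OC1=O | intermediate
16 | 7-[(tert-butyldimethylsilyloxy)methyl]-3,3,4-tris[4-(methoxymethoxy)phenyl]-5,6-dihydroisobenzofuran-1(3H)-one | CC(C)(C)[Si](C)(C)OCC1=C2C(=O)OC(c3ccc(OCOC)cc3)(c3ccc(OCOC)cc3)C2=C(c2ccc(OCOC)cc2)CC1 | intermediate
17 | 7-[(tert-butyldimethylsilyloxy)methyl]-3,3,4-tris[4-(methoxymethoxy)phenyl]isobenzofuran-1(3H)-one | CC(C)(C)[Si](C)(C)OCc1ccc(-c2ccc(OCOC)cc2)c2c1C(=O)OC2(c1ccc(OCOC)cc1)c1ccc(OCOC)cc1 | intermediate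
18 | 7-[(tert-butyldimethylsilyloxy)methyl]-3,3,4-tris[4-(methoxymethoxy)phenyl]-1,3-dihydroisobenzofuran-1-ol (racemic) | CC(C)(C)[Si](C)(C)OCc1ccc(-c2ccc(OCOC)cc2)c2c1C(O)OC2(c1ccc(OCOC)cc1)c1ccc(OCOC)cc1 | intermediate
19 | 6-[(tert-butyldimethylsilyloxy)methyl]-2-{hydroxybis[4-(methoxymethoxy)phenyl]methyl}-3-[4-(methoxymethoxy)phenyl]benzaldehyde | O=Cc1c(CO[Si](C)(C)C(C)(C)C)ccc(-c2ccc(OCOC)cc2)c1C(O)(c1ccc(OCOC)cc1)c1ccc(OCOC)cc1 | intermediate
20 | {3-[(tert-butyldimethylsilyloxy)methyl]-2-ethynyl-6-[4-(methoxymethoxy)phenyl]phenyl}bis[4-(methoxymethoxy)phenyl]methanol | C#Cc1c(CO[Si](C)(C)C(C)(C)C)ccc(-c2ccc(OCOC)cc2)c1C(O)(c1ccc(OCOC)cc1)c1ccc(OCOC)cc1 | intermediate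
21 | 4-iodophenol | Oc1ccc(I)cc1 | starting material
22 | 1-iodo-4-(methoxymethoxy)benzene | COCOc1ccc(I)cc1 | intermediate
23 | {3-[(tert-butyldimethylsilyloxy)methyl]-6-[4-(methoxymethoxy)phenyl]-2-{[4-(methoxymethoxy)phenyl]ethynyl}phenyl}bis[4-(methoxymethoxy)phenyl]methanol | CC(C)(C)[Si](C)(C)OCc1ccc(-c2ccc(OCOC)cc2)c(C(O)(c2ccc(OCOC)cc2)c2ccc(OCOC)cc2)c1C#Cc1ccc(OCOC)cc1 | intermediate
24 | 4,4'-(hydroxy{3-(hydroxymethyl)-6-(4-hydroxyphenyl)-2-[(4-hydroxyphenyl)ethynyl]phenyl}methylene)diphenol | OCc1ccc(-c2ccc(O)cc2)c(C(O)(c2ccc(O)cc2)c2ccc(O)cc2)c1C#Cc1ccc(O)cc1 | intermediate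
25 | selaginellin, 4-{[3-(hydroxymethyl)-6-(4-hydroxyphenyl)-2-[(4-hydroxyphenyl)ethynyl]phenyl](4-hydroxyphenyl)methylidene}cyclohexa-2,5-dien-1-one | O=C1C=CC(=C(c2ccc(O)cc2)c2c(-c3ccc(O)cc3)ccc(CO)c2C#Cc2ccc(O)cc2)C=C1 | target

## Step count and risks

Total step count: 16. Longest linear sequence: 11 steps (steps 3, 4, 5, 8, 9, 10, 11, 12, 13, 15, 16).

**Step 10 (key step).** Closure may be too slow. To reach the reactive conformer, the aryl-bearing vinyl arm must turn its aryl group towards the gem-diaryl carbon. At the temperature then needed, radical polymerisation or decomposition of the styrene-type alkenes could consume the triene. The fallback introduces the ring A C2 aryl group after ring A exists, so that the triene carries only a small ethoxy group at that position; it sets out from 5 and returns at 17. Stille coupling of 5 with tributyl(1-ethoxyvinyl)stannane [Pd(PPh3)4, toluene, 80 °C] at C4 should give 3-chloro-4-(1-ethoxyethenyl)-5,5-bis[4-(methoxymethoxy)phenyl]furan-2(5H)-one F1. Suzuki coupling of F1 with 13 under the conditions of step 9 should give 3-[3-(tert-butyldimethylsilyloxy)prop-1-en-2-yl]-4-(1-ethoxyethenyl)-5,5-bis[4-(methoxymethoxy)phenyl]furan-2(5H)-one F2. The less hindered thermal 6π closure of F2 should give 7-[(tert-butyldimethylsilyloxy)methyl]-4-ethoxy-3,3-bis[4-(methoxymethoxy)phenyl]-5,6-dihydroisobenzofuran-1(3H)-one F3. Brief hydrolysis of the enol ether (oxalic acid, wet THF) should give 7-[(tert-butyldimethylsilyloxy)methyl]-3,3-bis[4-(methoxymethoxy)phenyl]-6,7-dihydroisobenzofuran-1,4(3H,5H)-dione F4. DDQ dehydrogenation of F4 should give 7-[(tert-butyldimethylsilyloxy)methyl]-4-hydroxy-3,3-bis[4-(methoxymethoxy)phenyl]isobenzofuran-1(3H)-one F5. Tf2O and pyridine should then give 7-[(tert-butyldimethylsilyloxy)methyl]-3,3-bis[4-(methoxymethoxy)phenyl]-1-oxo-1,3-dihydroisobenzofuran-4-yl trifluoromethanesulfonate F6. Suzuki coupling of F6 with 4-(methoxymethoxy)phenylboronic acid [Pd(OAc)2, SPhos, K3PO4] should give 17.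

**Step 1.** The acid condensation may give mixtures through ortho attack on phenol, incomplete second arylation, or attack of phenol on the chlorinated double bond. The fallback forms the two aryl–carbon bonds with an organometallic reagent; it sets out from 1 and returns at 5. 4-(Methoxymethoxy)phenylmagnesium bromide F7 (2.2 equiv, from commercial 1-bromo-4-(methoxymethoxy)benzene and Mg) is added to 1 in THF at −78 °C. It should add twice at one carbonyl group, and mild acidic work-up should close the lactone to give 5 directly, with no separate protection step.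

**Step 8.** Site selectivity between the two chlorides may be poor, or insertion at the C4–Cl bond next to the quaternary carbon may be sluggish, leading to double coupling or recovered material. The fallback differentiates the two positions chemically, not by the catalyst; it sets out from 5 and returns at 14. Addition–elimination of hydroxide at C4 (NaOH, aqueous THF, then acid) should give 3-chloro-4-hydroxy-5,5-bis[4-(methoxymethoxy)phenyl]furan-2(5H)-one F8. Tf2O and i-Pr2NEt at −78 °C should give 4-chloro-2,2-bis[4-(methoxymethoxy)phenyl]-5-oxo-2,5-dihydrofuran-3-yl trifluoromethanesulfonate F9. The triflate of F9 is far more reactive than the C3 chloride, and Suzuki coupling with 10 [Pd(PPh3)4, K3PO4, dioxane, 50 °C] should give 14.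

**Step 9.** Transmetalation of the vinylboronate to the hindered C3–palladium intermediate may be slow, so that protodeboronation of 13 and reduction of the C–Cl bond take over. The fallback uses a more nucleophilic organozinc reagent made from a vinyl bromide (Negishi coupling); it sets out from 14 and returns at 15. Commercial 2-bromoallyl alcohol is silylated (TBSCl, imidazole) to [(2-bromoprop-2-en-1-yl)oxy](tert-butyl)dimethylsilane F10. Bromine–lithium exchange (t-BuLi, Et2O, −78 °C) and immediate addition of ZnCl2 at −78 °C, to forestall silyl migration, should give {3-[(tert-butyldimethylsilyl)oxy]prop-1-en-2-yl}zinc chloride F11. Coupling of F11 with 14 [Pd(P(t-Bu)3)2, THF, rt → 50 °C] should give 15.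

**Step 13.** The gem-diaryl group may hold the lactol closed so firmly that the diazophosphonate anion decomposes before it meets the aldehyde; the alkoxide may also add to the new alkyne. The fallback brings in the second alkyne carbon and its aryl group together, as a sulfone anion that attacks the lactone itself; it sets out from 17 and returns at 23, so steps 12, 13 and 15 are bypassed. 4-Hydroxybenzyl alcohol and PhSO2Na in aqueous formic acid should give 4-[(phenylsulfonyl)methyl]phenol F12. MOMCl and i-Pr2NEt should give 1-(methoxymethoxy)-4-[(phenylsulfonyl)methyl]benzene F13. The lithium derivative of F13 (n-BuLi, THF, −78 °C, 2.2 equiv) should open lactone 17 to 1-{6-[(tert-butyldimethylsilyloxy)methyl]-2-{hydroxybis[4-(methoxymethoxy)phenyl]methyl}-3-[4-(methoxymethoxy)phenyl]phenyl}-2-[4-(methoxymethoxy)phenyl]-2-(phenylsulfonyl)ethan-1-one F14. O-Phosphorylation of the enolate of F14 [KN(SiMe3)2, ClP(O)(OEt)2, THF] should give 1-{6-[(tert-butyldimethylsilyloxy)methyl]-2-{hydroxybis[4-(methoxymethoxy)phenyl]methyl}-3-[4-(methoxymethoxy)phenyl]phenyl}-2-[4-(methoxymethoxy)phenyl]-2-(phenylsulfonyl)ethenyl diethyl phosphate F15 as an E/Z mixture. Reductive elimination of F15 with Na/Hg in THF–MeOH at −20 °C should give 23.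

## Further compounds

F1 | step 10 | 3-chloro-4-(1-ethoxyethenyl)-5,5-bis[4-(methoxymethoxy)phenyl]furan-2(5H)-one | CCOC(=C)C1=C(Cl)C(=O)OC1(c1ccc(OCOC)cc1)c1ccc(OCOC)cc1
F2 | step 10 | 3-[3-(tert-butyldimethylsilyloxy)prop-1-en-2-yl]-4-(1-ethoxyethenyl)-5,5-bis[4-(methoxymethoxy)phenyl]furan-2(5H)-one | CCOC(=C)C1=C(C(=C)CO[Si](C)(C)C(C)(C)C)C(=O)OC1(c1ccc(OCOC)cc1)c1ccc(OCOC)cc1
F3 | step 10 | 7-[(tert-butyldimethylsilyloxy)methyl]-4-ethoxy-3,3-bis[4-(methoxymethoxy)phenyl]-5,6-dihydroisobenzofuran-1(3H)-one | CCOC1=C2C(=C(CO[Si](C)(C)C(C)(C)C)CC1)C(=O)OC2(c1ccc(OCOC)cc1)c1ccc(OCOC)cc1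
F4 | step 10 | 7-[(tert-butyldimethylsilyloxy)methyl]-3,3-bis[4-(methoxymethoxy)phenyl]-6,7-dihydroisobenzofuran-1,4(3H,5H)-dione (racemic) | O=C1CCC(CO[Si](C)(C)C(C)(C)C)C2=C1C(c1ccc(OCOC)cc1)(c1ccc(OCOC)cc1)OC2=O
F5 | step 10 | 7-[(tert-butyldimethylsilyloxy)methyl]-4-hydroxy-3,3-bis[4-(methoxymethoxy)phenyl]isobenzofuran-1(3H)-one | Oc1ccc(CO[Si](C)(C)C(C)(C)C)c2c1C(c1ccc(OCOC)cc1)(c1ccc(OCOC)cc1)OC2=O
F6 | step 10 | 7-[(tert-butyldimethylsilyloxy)methyl]-3,3-bis[4-(methoxymethoxy)phenyl]-1-oxo-1,3-dihydroisobenzofuran-4-yl trifluoromethanesulfonate | O=S(=O)(Oc1ccc(CO[Si](C)(C)C(C)(C)C)c2c1C(c1ccc(OCOC)cc1)(c1ccc(OCOC)cc1)OC2=O)C(F)(F)F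
F7 | step 1 | 4-(methoxymethoxy)phenylmagnesium bromide | COCOc1ccc([Mg]Br)cc1
F8 | step 8 | 3-chloro-4-hydroxy-5,5-bis[4-(methoxymethoxy)phenyl]furan-2(5H)-one | O=C1OC(c2ccc(OCOC)cc2)(c2ccc(OCOC)cc2)C(O)=C1Cl
F9 | step 8 | 4-chloro-2,2-bis[4-(methoxymethoxy)phenyl]-5-oxo-2,5-dihydrofuran-3-yl trifluoromethanesulfonate | O=C1OC(c2ccc(OCOC)cc2)(c2ccc(OCOC)cc2)C(OS(=O)(=O)C(F)(F)F)=C1Cl
F10 | step 9 | [(2-bromoprop-2-en-1-yl)oxy](tert-butyl)dimethylsilane | C=C(Br)CO[Si](C)(C)C(C)(C)C
F11 | step 9 | {3-[(tert-butyldimethylsilyl)oxy]prop-1-en-2-yl}zinc chloride | C=C([Zn]Cl)CO[Si](C)(C)C(C)(C)C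
F12 | step 13 | 4-[(phenylsulfonyl)methyl]phenol | Oc1ccc(CS(=O)(=O)c2ccccc2)cc1
F13 | step 13 | 1-(methoxymethoxy)-4-[(phenylsulfonyl)methyl]benzene | COCOc1ccc(CS(=O)(=O)c2ccccc2)cc1
F14 | step 13 | 1-{6-[(tert-butyldimethylsilyloxy)methyl]-2-{hydroxybis[4-(methoxymethoxy)phenyl]methyl}-3-[4-(methoxymethoxy)phenyl]phenyl}-2-[4-(methoxymethoxy)phenyl]-2-(phenylsulfonyl)ethan-1-one (racemic) | CC(C)(C)[Si](C)(C)OCc1ccc(-c2ccc(OCOC)cc2)c(C(O)(c2ccc(OCOC)cc2)c2ccc(OCOC)cc2)c1C(=O)C(c1ccc(OCOC)cc1)S(=O)(=O)c1ccccc1
F15 | step 13 | 1-{6-[(tert-butyldimethylsilyloxy)methyl]-2-{hydroxybis[4-(methoxymethoxy)phenyl]methyl}-3-[4-(methoxymethoxy)phenyl]phenyl}-2-[4-(methoxymethoxy)phenyl]-2-(phenylsulfonyl)ethenyl diethyl phosphate (E/Z mixture) | CCOP(=O)(OCC)OC(=C(c1ccc(OCOC)cc1)S(=O)(=O)c1ccccc1)c1c(CO[Si](C)(C)C(C)(C)C)ccc(-c2ccc(OCOC)cc2)c1C(O)(c1ccc(OCOC)cc1)c1ccc(OCOC)cc1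
A1 | alternative 1 | {3-chloro-4'-(methoxymethoxy)-4-[(triisopropylsilyloxy)methyl]biphenyl-2-yl}[4-(methoxymethoxy)phenyl]methanone | COCOc1ccc(C(=O)c2c(-c3ccc(OCOC)cc3)ccc(CO[Si](C(C)C)(C(C)C)C(C)C)c2Cl)cc1
A2 | alternative 2 | dimethyl[3-(methoxymethoxy)prop-1-yn-1-yl]{[1,1,3-tris(4-(methoxymethoxy)phenyl)prop-2-yn-1-yl]oxy}silane | COCOCC#C[Si](C)(C)OC(C#Cc1ccc(OCOC)cc1)(c1ccc(OCOC)cc1)c1ccc(OCOC)cc1
A3 | alternative 2 | acetylene | C#C
A4 | alternative 2 | 7-[(methoxymethoxy)methyl]-1,1-dimethyl-3,3,4-tris[4-(methoxymethoxy)phenyl]-1,3-dihydro-2,1-benzoxasilole | COCOCc1ccc(-c2ccc(OCOC)cc2)c2c1[Si](C)(C)OC2(c1ccc(OCOC)cc1)c1ccc(OCOC)cc1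
A5 | alternative 3 | methyl 3-[(tert-butyldiphenylsilyloxy)methyl]-2-hydroxy-6-[4-(triisopropylsilyloxy)phenyl]benzoate | COC(=O)c1c(O)c(CO[Si](c2ccccc2)(c2ccccc2)C(C)(C)C)ccc1-c1ccc(O[Si](C(C)C)(C(C)C)C(C)C)cc1
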